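**Plan**

1. Atoms carry labdane numbers. Retrosynthesis cuts ring A at C3–C4 and C5–C10 (the second cut also opens ring B), then C1–C2, C10–C20 and C9–C10; what remains (C4–C9, C11–C19) is (2E,6E)-farnesol.
2. Enabling feature: on ring B the C8 oxygen and the C10 methyl (C20) are cis-1,3 (both axial), so they can be tied as a γ-lactone with C20 as its carbonyl. C10 then is an α-acyl radical site held over the C5=C4 isopropylidene terminus, and the gem-dimethyl carbon C4 faces a C3 nitrile.
3. Forward: farnesol → (R)-nerolidol → C8,C9-epoxide → acetylide opening (C10, C1) → carbonylative lactonisation (C20) → cyanomethyl addition (C2, C3) and bromination → radical bicyclisation (ring B, then ring A) → C3 ketone to bromide → lactone C20 to methyl.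
4. Stereochemistry: C13 from Sharpless epoxidation; C8/C9 from a hydroxyl-directed epoxidation and anti opening; C10 and C5 from the lactone template and chair closures; C3 from equatorial hydride delivery, then SN2 inversion.

Key step: step 9

Remark: commercial (2E,6E)-farnesol is taken as geometrically pure; bromide 10 is used as both C10 epimers, which converge because C10 becomes a planar radical.

**Step 1**
Reactants: 1 (2E,6E)-farnesol
Product: 2 (2R,3R)-2,3-epoxyfarnesol
Conditions: Ti(Oi-Pr)4 (cat.), D-(−)-diethyl tartrate, t-BuOOH, 4 Å MS, CH2Cl2, −20 °C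
Reagents that add atoms: tert-butyl hydroperoxide, CC(C)(C)OO
Why: Sharpless asymmetric epoxidation of the allylic alcohol; the D-tartrate–titanium complex delivers oxygen to one face of the C13=C14 alkene only (the other two alkenes are not directed), which fixes the later C13 carbinol as R.

**Step 2**
Reactants: 2 (2R,3R)-2,3-epoxyfarnesol
Product: 3 2,3-epoxyfarnesyl iodide
Conditions: PPh3, I2, imidazole, Et2O–MeCN, 0 °C
Reagents that add atoms: iodine, II
Why: Garegg–Samuelsson (Appel-type) iodination of the primary alcohol through the alkoxyphosphonium ion; the epoxide stereocentres are not touched.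

**Step 3**
Reactants: 3 2,3-epoxyfarnesyl iodide
Product: 4 (3R,6E)-nerolidol
Conditions: Zn dust, AcOH, EtOH, 25 °C
Reagents that add atoms: none
Why: Zinc inserts into the C–I bond and the β-oxido organozinc fragments (Boord-type reductive opening of a 2,3-epoxy iodide) to the tertiary allylic alcohol with the C13–O bond intact, so C13 stays R.

**Step 4**
Reactants: 4 (3R,6E)-nerolidol
Product: 5 (3R,6R,7R)-6,7-epoxynerolidol
Conditions: Hf(Ot-Bu)4 (cat.), chiral bis-hydroxamic acid ligand (cat., the enantiomer that gives the 8R,9R epoxide), cumene hydroperoxide, 4 Å MS, toluene, 0 °C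
Reagents that add atoms: cumene hydroperoxide, CC(C)(OO)c1ccccc1
Why: Hydroxyl-directed asymmetric epoxidation of a bishomoallylic alcohol with a hafnium bis-hydroxamate catalyst; the bound C13 alkoxide delivers the peroxide oxygen to the electron-rich C8=C9 alkene four atoms away (not to the remote isopropylidene group or the less nucleophilic vinyl group), and the ligand sets the 8R,9R face.

**Step 5**
Reactants: 5 (3R,6R,7R)-6,7-epoxynerolidol
Product: 6 triethylsilyl ether of 5
Conditions: Et3SiOTf, 2,6-lutidine, CH2Cl2, −78 °C
Reagents that add atoms: triethylsilyl trifluoromethanesulfonate, CC[Si](CC)(CC)OS(=O)(=O)C(F)(F)F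
Why: Silylation of the tertiary alcohol with a silyl triflate and a hindered base protects O13 and removes the nucleophile that could open the epoxide.

**Step 6**
Reactants: 6 triethylsilyl ether of 5
Product: 7 homopropargylic alcohol (C9 ethynyl and C8 tertiary hydroxyl)
Conditions: LiC≡CH·H2NCH2CH2NH2, DMSO, 25 °C; aq. NH4Cl
Reagents that add atoms: lithium acetylide–ethylenediamine complex, [Li+].[C-]#C.NCCN
Why: SN2 opening of the trisubstituted epoxide by acetylide in a dipolar aprotic solvent occurs at the less substituted carbon C9 with inversion, which sets C9 (R) anti to the retained C8–O bond (C8 R).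

**Step 7**
Reactants: 7 homopropargylic alcohol
Product: 8 α-methylene-γ-butyrolactone (O8–C20(=O)–C10(=C1H2))
Conditions: PdCl2 (cat.), SnCl2 (cat.), PPh3, CO (7 atm), MeCN, 75 °C
Reagents that add atoms: carbon monoxide, [C-]#[O+]
Why: Palladium-catalysed cyclocarbonylation of a homopropargylic alcohol (alkoxycarbonylpalladium formation, syn insertion of the alkyne, protonolysis) gives the α-methylene lactone; no stereocentre is touched and C20 enters as the lactone carbonyl.

**Step 8**
Reactants: 8 α-methylene-γ-butyrolactone
Product: 10 α-bromo-α-(2-cyanoethyl) lactone (both C10 epimers), via lithium lactone enolate 9 (not isolated)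
Conditions: LiN(i-Pr)2, MeCN, THF–DMPU, −78 °C; add 8; then BrCl2C–CCl2Br, −78 °C
Reagents that add atoms: acetonitrile, CC#N; 1,2-dibromo-1,1,2,2-tetrachloroethane, BrC(Cl)(Cl)C(Cl)(Cl)Br
Why: Michael addition of lithioacetonitrile to the exocyclic enoate gives the lactone enolate, which is brominated in the same flask (electrophilic α-halogenation); the new C10 centre needs no control because it becomes a planar radical in step 9.

**Step 9**
Reactants: 10 α-bromo-α-(2-cyanoethyl) lactone
Product: 12 tricyclic keto lactone (3-oxo-20,8-olide), via ketimine 11 (not isolated)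
Conditions: (Me3Si)3SiH (syringe pump), AIBN, toluene, 90 °C, high dilution; then AcOH–NaOAc buffer, THF–H2O, 25 °C
Reagents that add atoms: water, O
Why: The silyl radical abstracts bromine from 10 to give the electrophilic tertiary α-lactone radical at C10, which adds to C5, the CH end of the electron-rich isopropylidene group; the tertiary C4 radical so formed adds to the nitrile carbon C3, and the iminyl radical is reduced by the silane to ketimine 11, which is hydrolysed to the ketone. The closest known reaction type is the silane- or stannane-mediated radical polycyclisation of an α-halo carbonyl compound with a nitrile as terminator. Ring B closes 6-exo-trig (C10 to C5, chair, forming with the lactone a 6-oxabicyclo[3.2.1]octan-7-one) and ring A closes 6-exo-dig (C4 to C3, chair). At C10 the lactone ties O8 to C20, so the new C10–C5 bond can only form on the lactone face that carries the C7 chain, which leaves C20 and O8 cis-diaxial on ring B and C1 equatorial; at C5 the CMe2 radical takes the equatorial site because the axial one is syn-diaxial to the C11 chain on C9, so H5 ends trans to C20 and ring A closes trans-fused. The step needs the prenyl terminus to win over the side-chain vinyl group and cyclisation to win over 1,5-hydrogen transfer from C6: the electrophilic radical prefers the trisubstituted alkene, attack on the vinyl group would have to occur at its internal carbon next to quaternary C13, and slow addition of the silane keeps both radicals alive long enough to cyclise.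

**Step 10**
Reactants: 12 tricyclic keto lactone
Product: 13 axial C3 alcohol (OH trans to C20)
Conditions: LiBH(s-Bu)3, THF, −78 °C
Reagents that add atoms: none
Why: The bulky trialkylborohydride attacks the C3 ketone from the equatorial direction (1,2-reduction under steric approach control, as for 4,4-dimethyl-3-oxodecalins), giving the axial alcohol while the hindered lactone is untouched at −78 °C.

**Step 11**
Reactants: 13 axial C3 alcohol
Product: 14 equatorial C3 bromide (3R) lactone
Conditions: PPh3, CBr4, 2,6-lutidine, CH2Cl2, 0 → 40 °C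
Reagents that add atoms: carbon tetrabromide, BrC(Br)(Br)Br
Why: Appel reaction; bromide displaces the alkoxyphosphonium group in an SN2 step with inversion, turning the axial alcohol into the equatorial bromide cis to C20.

**Step 12**
Reactants: 14 equatorial C3 bromide lactone
Product: 15 lactol (C20 hemiacetal)
Conditions: i-Bu2AlH, CH2Cl2, −78 °C; aq. potassium sodium tartrate
Reagents that add atoms: none
Why: Partial reduction of the lactone stops at the tetrahedral aluminium hemiacetal at low temperature and gives the lactol; the secondary bromide, silyl ether and vinyl group are inert.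

**Step 13**
Reactants: 15 lactol
Product: 17 13-O-triethylsilyl ether of the target, via C20 tosylhydrazone 16 (not isolated)
Conditions: TsNHNH2, THF, 40 °C; then catecholborane, CHCl3, 0 °C; NaOAc·3H2O, 60 °C
Reagents that add atoms: none
Why: The lactol opens to the C20 aldehyde, which condenses to the tosylhydrazone; hydroboration of C=N and base-induced loss of sulfinate and N2 (a mild Wolff–Kishner-type deoxygenation) leave C20 as the methyl group and free the C8 hydroxyl without touching the bromide.

**Step 14**
Reactants: 17 13-O-triethylsilyl ether of the target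
Product: 18 target diol
Conditions: HF·pyridine, pyridine, THF, 0 → 25 °C
Reagents that add atoms: none
Why: Fluoride-mediated cleavage of the tertiary triethylsilyl ether under buffered conditions releases the C13 hydroxyl without elimination of the equatorial bromide.

**Compound list**

1 | (2E,6E)-farnesol | OC/C=C(\C)CC/C=C(\C)CCC=C(C)C | starting material
2 | (2R,3R)-2,3-epoxyfarnesol (6E) | OC[C@H]1O[C@]1(C)CC/C=C(\C)CCC=C(C)C | intermediate
3 | 2,3-epoxyfarnesyl iodide (epoxide carbons configured as in 2; 6E) | IC[C@H]1O[C@]1(C)CC/C=C(\C)CCC=C(C)C | intermediate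
4 | (3R,6E)-nerolidol | C=C[C@](C)(O)CC/C=C(\C)CCC=C(C)C | intermediate
5 | (3R,6R,7R)-6,7-epoxynerolidol (labdane C13 R, C9 R, C8 R) | C=C[C@](C)(O)CC[C@H]1O[C@]1(C)CCC=C(C)C | intermediate
6 | 3-O-triethylsilyl-(3R,6R,7R)-6,7-epoxynerolidol | C=C[C@](C)(O[Si](CC)(CC)CC)CC[C@H]1O[C@]1(C)CCC=C(C)C | intermediate
7 | (3R,6R,7R)-6-ethynyl-3,7,11-trimethyl-3-(triethylsilyloxy)dodeca-1,10-dien-7-ol | C=C[C@](C)(O[Si](CC)(CC)CC)CC[C@H](C#C)[C@](C)(O)CCC=C(C)C | intermediate
8 | (4R,5R)-5-methyl-3-methylidene-5-(4-methylpent-3-enyl)-4-[(3R)-3-methyl-3-(triethylsilyloxy)pent-4-enyl]oxolan-2-one | C=C[C@](C)(O[Si](CC)(CC)CC)CC[C@@H]1C(=C)C(=O)O[C@]1(C)CCC=C(C)C | intermediate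
9 | lithium enolate of the 3-(2-cyanoethyl) lactone (C8, C9, C13 as in 8) | [Li+].C=C[C@](C)(O[Si](CC)(CC)CC)CC[C@@H]1C(CCC#N)=C([O-])O[C@]1(C)CCC=C(C)C | intermediate
10 | 3-bromo-3-(2-cyanoethyl) lactone (both C10 epimers; C8, C9, C13 as in 8) | C=C[C@](C)(O[Si](CC)(CC)CC)CC[C@@H]1C(Br)(CCC#N)C(=O)O[C@]1(C)CCC=C(C)C | intermediate
11 | tricyclic ketimine (3-imino analogue of 12) | C=C[C@](C)(O[Si](CC)(CC)CC)CC[C@@H]1[C@]23CCC(=N)C(C)(C)[C@H]2CC[C@@]1(C)OC3=O | intermediate
12 | 3-oxo-13-(triethylsilyloxy)labd-14-en-20,8-olide (C20 and O8 cis; H5 and C11 trans to C20; 13R) | C=C[C@](C)(O[Si](CC)(CC)CC)CC[C@@H]1[C@]23CCC(=O)C(C)(C)[C@H]2CC[C@@]1(C)OC3=O | intermediate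
13 | 3-hydroxy lactone, OH axial and trans to C20 (other centres as in 12) | C=C[C@](C)(O[Si](CC)(CC)CC)CC[C@@H]1[C@]23CC[C@H](O)C(C)(C)[C@H]2CC[C@@]1(C)OC3=O | intermediate
14 | (3R)-3-bromo lactone, Br equatorial and cis to C20 | C=C[C@](C)(O[Si](CC)(CC)CC)CC[C@@H]1[C@]23CC[C@@H](Br)C(C)(C)[C@H]2CC[C@@]1(C)OC3=O | intermediate
15 | lactol of 14 (C20 hemiacetal, both anomers) | C=C[C@](C)(O[Si](CC)(CC)CC)CC[C@@H]1[C@]23CC[C@@H](Br)C(C)(C)[C@H]2CC[C@@]1(C)OC3O | intermediate
16 | C20 aldehyde tosylhydrazone with free C8 hydroxyl | C=C[C@](C)(O[Si](CC)(CC)CC)CC[C@@H]1[C@]2(C=NNS(=O)(=O)c3ccc(C)cc3)CC[C@@H](Br)C(C)(C)[C@H]2CC[C@@]1(C)O | intermediate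
17 | 13-O-triethylsilyl ether of the target | C=C[C@](C)(O[Si](CC)(CC)CC)CC[C@@H]1[C@]2(C)CC[C@@H](Br)C(C)(C)[C@H]2CC[C@@]1(C)O | intermediate
18 | (1R,2R,4aS,6R,8aR)-6-bromo-1-[(3R)-3-hydroxy-3-methylpent-4-en-1-yl]-2,5,5,8a-tetramethyldecahydronaphthalen-2-ol (labdane numbers: 3R,5S,8R,9R,10R,13R) | C=C[C@](C)(O)CC[C@@H]1[C@]2(C)CC[C@@H](Br)C(C)(C)[C@H]2CC[C@@]1(C)O | target

**Step count**

Total: 14 steps. Longest linear sequence: 14 steps (fully linear from 1).

**Steps most likely to fail**

1. Step 9. The C4 radical may take a hydrogen (from the silane or from C2–H) before the slow, reversible addition to the nitrile. The C10 radical may also abstract the allylic C6 hydrogen or add to the side-chain vinyl group. Fallback (carbonyl instead of nitrile as terminator): the fallback sets out from 8. CuBr·SMe2-catalysed conjugate addition of (1,3-dioxolan-2-ylmethyl)magnesium bromide and enolate bromination with BrCl2C–CCl2Br should give the acetal bromolactone F1. Mild acetal hydrolysis (pyridinium tosylate, acetone–water) should give the aldehyde bromolactone F2. Bu3SnH/AIBN in benzene at 80 °C then closes ring B as before and ring A by 6-exo addition of the C4 radical to the aldehyde, whose alkoxy radical is trapped very fast by the stannane, to give the C3 carbinol F3 (either epimer). Dess–Martin oxidation returns to 12.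

2. Step 4. The chiral catalyst may give poor facial control on a tertiary bishomoallylic alcohol, and the free hydroxyl may open the new epoxide to a tetrahydrofuran. Fallback (substrate-directed site control and separation instead of catalyst control): the fallback sets out from 4. VO(acac)2 and t-BuOOH, which epoxidise only the hydroxyl-directed C8=C9 alkene, should give 5 together with the 8S,9S-epoxide F4. Immediate silylation as in step 5 should give 6 and the silyl ether F5, which are separated by chromatography; the route resumes at 6.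

3. Step 11. E2 loss of the axial leaving group toward C2, or a methyl shift from C4, may outrun the hindered SN2 at the neopentyl centre. Fallback (isolated sulfonate and ion-pair displacement instead of in-situ phosphonium activation): the fallback sets out from 13. Tf2O with 2,6-di-tert-butylpyridine at −78 °C should give the axial triflate F6, which is displaced at low temperature by Bu4NBr in toluene with inversion to return to 14.

**Further compounds**

F1 | step 9 | 3-bromo-3-[2-(1,3-dioxolan-2-yl)ethyl] lactone (C10 epimers; C8, C9, C13 as in 8) | C=C[C@](C)(O[Si](CC)(CC)CC)CC[C@@H]1C(Br)(CCC2OCCO2)C(=O)O[C@]1(C)CCC=C(C)C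
F2 | step 9 | 3-bromo-3-(3-oxopropyl) lactone (C10 epimers; C8, C9, C13 as in 8) | C=C[C@](C)(O[Si](CC)(CC)CC)CC[C@@H]1C(Br)(CCC=O)C(=O)O[C@]1(C)CCC=C(C)C
F3 | step 9 | 3-hydroxy-13-(triethylsilyloxy)labd-14-en-20,8-olide (C3 epimers; other centres as in 12) | C=C[C@](C)(O[Si](CC)(CC)CC)CC[C@@H]1[C@]23CCC(O)C(C)(C)[C@H]2CC[C@@]1(C)OC3=O
F4 | step 4 | (3R,6S,7S)-6,7-epoxynerolidol | C=C[C@](C)(O)CC[C@@H]1O[C@@]1(C)CCC=C(C)C
F5 | step 4 | 3-O-triethylsilyl-(3R,6S,7S)-6,7-epoxynerolidol | C=C[C@](C)(O[Si](CC)(CC)CC)CC[C@@H]1O[C@@]1(C)CCC=C(C)C
F6 | step 11 | axial C3 trifluoromethanesulfonate of 13 | C=C[C@](C)(O[Si](CC)(CC)CC)CC[C@@H]1[C@]23CC[C@H](OS(=O)(=O)C(F)(F)F)C(C)(C)[C@H]2CC[C@@]1(C)OC3=O
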